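- 0.416 /M is the number I would reckon with: the bis constant K = D/(M·B). Here D and M are bis adduct and first product, and B is the partner not yet built into product, taken as its charge minus M minus 2D. It is a rough mean of the violet readings from 1.33 h on.

| setting | violet | summer | dawn | midnight |
|---|---|---|---|---|
| starting material | 1 M (in portions, 4) | 1.0 M (in portions, 4) | 1.0 M (in portions, 4) | 1.0 M (in portions, 4) |
| partner | 0.61 M | 0.500 M | 1.20 M | 3.00 M |
| remark | run made earlier; portions every 30 min | the portions of starting material follow each other after 30 min, the first at the start | the portions of starting material follow each other after 30 min, the first at the start | the portions of starting material follow each other after 30 min, the first at the start |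
| time |  | 4.0 h | 4.0 h | 4.0 h |

violet run (percent of the starting material charged)

| time / h | first product / % | bis adduct / % |
|---|---|---|
| 0.250 | 5.6 | 0 |
| 0.667 | 14.0 | 2.2 |
| 1.33 | 26.5 | 3.0 |
| 2.00 | 36.8 | 2.5 |
| 3.00 | 43.9 | 2.6 |

(readings scatter by 1 percentage point)

- which of these holds the largest part of the starting material at the end of summer (bis adduct / starting material / first product)
- which of these holds the largest part of the starting material at the end of dawn (bis adduct / starting material / first product)
- which of these holds the largest part of the starting material at the end of midnight (bis adduct / starting material / first product)
- amount of first product at the end of summer, in percent of the starting material charged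



- You suspect that a large partner excess carries first product on to bis adduct with time. In violet, though, bis adduct reads 3.0% at 1.33 h and 2.6% at 3.00 h, while first product climbs from 26.5% to 43.9%. So I let D/M follow K·B and solve both ends.
- Partner-short end: in summer partner is the limiting reagent, and its 0.500 M against 1.0 M leaves at least 50.0% of the starting material once all portions are in, so I call starting material. The violet readings at 3.00 h put 80.5% of its partner into M + 2D, and that share of the summer partner gives about 40.2% as M + 2D, which I take for first product.
- Partner-rich end: in midnight, suppose D equalled M, each half of the charge. Then K·B comes to 0.624, below the 1 supposed. One more pass gives D/M of 0.672, so I call first product.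
- Dawn lies near the lean end: taking the whole charge as first product, I get B of 0.200 M and D/M of 0.0832, so I call first product.
- The forecast named starting material for summer, first product for dawn and bis adduct for midnight, with 41% (36% to 45%) first product in summer, its midnight call being “the least certain call”.

    starting material + partner → first product (k = 2.90 /M/h)
    partner + first product ⇌ bis adduct (K = 0.770 /M, k = 5.30 /M/h)
    partner ⇌ dormant form (K = 0.940, k = 0.690 /h)
    first product → decomposed reagent (k = 0.0500 /h)

- Summer ends with starting material at 56.2% and first product at 38.0%, dawn with first product at 68.9%, and midnight with first product at 55.6% against 35.9% bis adduct, a D/M of 0.646 beside my 0.672. At the end of summer the bis step alone, both ways together, relaxes with a half-life of 0.0772 h, far shorter than the 4.0 h run. The summer recipe with 2.0 M of partner has K·B of 0.294 by the same reckoning, and that flask holds 20.7% bis adduct on 67.9% first product, a D/M of 0.305.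

The runs are simulated for substances that don't exist.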